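The readings were generated by integration on assumed constants, and the scatter is random.

**The ratio.** Side product over target is the ratio I follow through these flasks; the share asked for is that ratio in another form.

| flask | substrate | partner | protic impurity | remark | time |
|---|---|---|---|---|---|
| winter | 17 mM | 13.6 mM | 17 mM | run made earlier |  |
| dusk | 17 mM | 6.8 mM | 17 mM | run made earlier |  |
| midnight | 17 mM | 10 mM | 17 mM | run made earlier |  |
| autumn | 17 mM | 13.6 mM | 34 mM | run made earlier |  |
| Saturday's | 17 mM (in portions, 5, over 40 h) | 13.6 mM | 17.0 mM | first portion at the start, last at 40 h | 50 h |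
| Monday's | 17 mM (fed, over 40 h) | 13.6 mM | 17.0 mM | all else is in the flask from the start; the feed brings no volume worth counting | 50 h |
| Wednesday's | 17 mM | 13.6 mM | 17.0 mM | everything together at the start | 50 h |
| Thursday's | 17 mM | 13.6 mM (fed, over 40 h) | 17.0 mM | all else is in the flask from the start; the feed brings no volume worth counting | 50 h |

| run | time / h | target / % | side product / % | substrate / % |
|---|---|---|---|---|
| winter | 4.00 | 24.4 | 7.2 | 51.8 |
| winter | 10.0 | 26.0 | 6.9 | 50.2 |
| winter | 20.0 | 25.5 | 7.7 | 50.6 |
| winter | 48.0 | 25.2 | 7.2 | 50.7 |
| dusk | 12.0 | 15.0 | 1.3 | 73.5 |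
| dusk | 25.0 | 14.4 | 2.2 | 73.6 |
| dusk | 40.0 | 14.1 | 2.2 | 74.3 |
| dusk | 48.0 | 14.6 | 2.2 | 73.2 |
| midnight | 4.00 | 20.1 | 4.0 | 63.1 |
| midnight | 10.0 | 19.9 | 3.7 | 62.5 |
| midnight | 20.0 | 20.3 | 4.2 | 62.5 |
| midnight | 48.0 | 20.3 | 4.3 | 62.8 |
| autumn | 4.00 | 20.2 | 5.4 | 61.2 |
| autumn | 10.0 | 19.9 | 5.9 | 60.6 |
| autumn | 20.0 | 19.6 | 6.1 | 60.9 |
| autumn | 48.0 | 20.4 | 5.9 | 60.2 |

(standard deviation of a reading: 0.3 percentage points)



- the flask with the highest share of target in target plus side product ("all alike" if they lie within 1.5 percentage points) (Saturday's / Monday's / Wednesday's / Thursday's / all alike)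
- share of target in target plus side product at the end, Saturday's
- share of target in target plus side product at the end, Monday's
- share of target in target plus side product at the end, Wednesday's
- share of target in target plus side product at the end, Thursday's

**Fastest rung.** In the midnight run, target reads 20.1% at 4.00 h and 20.3% at 48.0 h, while substrate stays near 62.8%. I therefore take partner as the limiting reagent. The gap lies within about one scatter, 0.3 percentage points. If I take that scatter as the size of the gap left at the first reading, an exponential fall gives partner a lifetime τ of roughly 0.949 h, which is an estimate from scattered readings and not a bound.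

**Middle rung.** In a batch, I take the mean partner level met by the reaction as 6.80 mM for the winter run. Its ratio of 0.286 then gives κ, side product per target per mM of partner, of 0.0420 mM⁻¹. The dusk run gives 0.0443 mM⁻¹. The share is one over one plus κ times the level, so Wednesday's, which repeats the winter recipe, comes to 77.8%.

**Slowest rung.** I count turnovers: N, the feed time over τ, is the number of partner lifetimes in a feed, here 42.1. Because the lifetime is far shorter than the feed, partner in Thursday's is used about as it arrives, and rests near its charge over N, 0.323 mM. That gives 98.7%, higher than Wednesday's. Saturday's and Monday's feed substrate instead, so N does not apply to them.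

**The forecast.** It gives 78.5% for Saturday's, 87.5% for Monday's, 77.8% for Wednesday's and 98.8% for Thursday's, and names Thursday's: “partner stays near 2%, giving about 99%”.

**The flasks.** The flasks give 77.6%, 87.2%, 78.1% and 98.4% in that order, so Thursday's leads.

    substrate + partner → target (k = 0.744 L mol⁻¹ min⁻¹)
    substrate + 2 partner → side product (k = 19.2 L² mol⁻² min⁻¹)
    target ⇌ isomer of the product (K = 0.670, k = 0.0416 min⁻¹)
    partner + protic impurity → quenched reagent (k = 0.327 L mol⁻¹ min⁻¹)

**At rest.** Thursday's holds 30.9% target against 0.512% side product. With its feed cut to 12.0 h, N falls to 12.6, the rule gives 95.7%, and that flask gives 95.4%. Thursday's partner stands at 3.84% of its charge at 40.0 h and 0.00859% at 50.0 h, so little can still react. At 500 h partner reads 0%, substrate 47.9%, side product 0.512%, and the share 98.4%.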